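The C1–C2 bond of the indane (C1 bears the 4-hydroxybenzoyl group, C2 the 4-hydroxyphenyl group) is disconnected with C1 carried as a ketone. A rhodium-catalysed enantioselective intramolecular hydroacylation of a 2-(1-arylvinyl)benzaldehyde closes the five-membered ring: the aldehyde carbon on resorcinol ring A becomes C1, the vinyl CH2 becomes C2, and hydride delivery to the diaryl carbon sets C3, the only catalyst-set stereocentre. The step exploits that C1 is attached to ring A carbon C7a and that C3 is a diarylmethine. α-Arylation, enol triflate formation and acylation then give a C1=C2 indenyl ketone, and one hydrogenation anti to the C3 aryl sets C1 and C2, all-cis, while removing the benzyl ethers.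

Key step: step 4

Remark on numbering and configuration: indane numbering of the target is used in all explanations (C1 aroyl carbon, C2 4-hydroxyphenyl carbon, C3 3,5-dihydroxyphenyl carbon, ring A = fused resorcinol ring C3a–C7a); the target reads as (1R,2R,3R), which places all three substituents on the same face (all-cis).

Assumption: (R)-BINAP is taken to deliver (3R)-7 in step 4; should the sense of induction be the opposite, (S)-BINAP is used.

Step 1
Reactants: 1 3,5-bis(benzyloxy)benzaldehyde
Product: 2 2-bromo-3,5-bis(benzyloxy)benzaldehyde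
Conditions: NBS (1.05 equiv), MeCN, 0 °C to rt, dark
Reagents that add atoms: N-bromosuccinimide, O=C1CCC(=O)N1Br
Why: Electrophilic aromatic bromination should occur at C2, the position para to one benzyloxy group and ortho to the other, as is usual for 3,5-dialkoxybenzaldehydes, because C4 is flanked by two ether groups and the unactivated benzyl rings do not react in the dark.

Step 2
Reactants: 3 1-[3,5-bis(benzyloxy)phenyl]ethan-1-one
Product: 4 1-[3,5-bis(benzyloxy)phenyl]ethenyl trifluoromethanesulfonate
Conditions: KN(SiMe3)2 (1.1 equiv), THF, −78 °C; PhNTf2 (1.1 equiv), −78 to 0 °C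
Reagents that add atoms: N-phenylbis(trifluoromethanesulfonimide), O=S(=O)(N(c1ccccc1)S(=O)(=O)C(F)(F)F)C(F)(F)F
Why: Enol triflate formation: the methyl ketone is deprotonated by the hindered amide base and the potassium enolate is O-sulfonylated by PhNTf2, one equivalent of base at low temperature preventing elimination of the 1-arylvinyl triflate to the arylalkyne.

Step 3
Reactants: 4 1-[3,5-bis(benzyloxy)phenyl]ethenyl trifluoromethanesulfonate, 2 2-bromo-3,5-bis(benzyloxy)benzaldehyde
Product: 6 3,5-bis(benzyloxy)-2-{1-[3,5-bis(benzyloxy)phenyl]ethenyl}benzaldehyde, via alkenyl pinacolboronate 5 (not isolated)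
Conditions: B2pin2 (1.1 equiv), PdCl2(PPh3)2 (3 mol%), PPh3, KOPh, toluene, 50 °C; then 2, Pd(OAc)2 (3 mol%), SPhos, aq. K3PO4, 80 °C
Reagents that add atoms: none
Why: Miyaura borylation of the alkenyl triflate followed in the same flask by Suzuki–Miyaura cross-coupling with the di-ortho-substituted aryl bromide 2 (SPhos promotes the hindered coupling) should give the 1,1-diarylethylene, the aldehyde and benzyl ethers being inert to the mildly basic conditions.

Step 4
Reactants: 6 3,5-bis(benzyloxy)-2-{1-[3,5-bis(benzyloxy)phenyl]ethenyl}benzaldehyde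
Product: 7 (3R)-4,6-bis(benzyloxy)-3-[3,5-bis(benzyloxy)phenyl]-2,3-dihydro-1H-inden-1-one
Conditions: [Rh(nbd)2]BF4 (5 mol%), (R)-BINAP (5.5 mol%), activated with H2 then purged with Ar, CH2Cl2–acetone, 25 °C
Reagents that add atoms: none
Why: Oxidative addition of the aldehyde C–H bond of 6 to the cationic monovalent rhodium bisphosphine complex gives an acyl rhodium hydride, the twisted 1,1-diarylethylene chelates, and migratory insertion places hydride on the internal carbon (C3) and rhodium on the terminal CH2, giving a six-membered acyl–alkyl rhodacycle whose C–C reductive elimination forms the C1–C2 bond. The closest known reaction type is the Rh–BINAP-catalysed enantioselective intramolecular hydroacylation of 2-(1-substituted vinyl)benzaldehydes to 3-substituted indan-1-ones. The five-membered ring is closed by reductive elimination from the rhodacycle, formally a 5-endo-trig addition of the acyl C–H bond across the alkene, which is allowed because the bond forms at the metal and not by direct attack on the alkene. The only new stereocentre, C3, is set under catalyst control when the chiral bisphosphine differentiates the two alkene faces in the hydride insertion; C2 remains a methylene. The step needs regioselective hydride delivery to the internal carbon and must outrun decarbonylation: the opposite insertion would demand a strained four-membered ring closure, the alkene has no allylic hydrogen through which it could isomerise, and chelation of the ortho alkene to the acyl hydride at room temperature disfavours CO extrusion.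

Step 5
Reactants: 7 (3R)-4,6-bis(benzyloxy)-3-[3,5-bis(benzyloxy)phenyl]-2,3-dihydro-1H-inden-1-one, 8 1-(benzyloxy)-4-bromobenzene
Product: 9 (2R,3R)-4,6-bis(benzyloxy)-2-[4-(benzyloxy)phenyl]-3-[3,5-bis(benzyloxy)phenyl]-2,3-dihydro-1H-inden-1-one (2,3-trans)
Conditions: Pd(OAc)2 (3 mol%), P(t-Bu)3·HBF4 (6 mol%), NaOt-Bu (2.2 equiv), toluene, 70 °C, Ar; aq. NH4Cl
Reagents that add atoms: none
Why: Palladium-catalysed α-arylation of the ketone enolate (Buchwald–Hartwig type), known for 3-aryl-indan-1-ones, can only occur at C2, leaves the non-acidic C3 stereocentre untouched and, through equilibration of the product enolate on work-up, should give the 2,3-trans isomer (the C2 configuration is erased in step 6 anyway).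

Step 6
Reactants: 9 (2R,3R)-4,6-bis(benzyloxy)-2-[4-(benzyloxy)phenyl]-3-[3,5-bis(benzyloxy)phenyl]-2,3-dihydro-1H-inden-1-one
Product: 10 (1R)-5,7-bis(benzyloxy)-2-[4-(benzyloxy)phenyl]-1-[3,5-bis(benzyloxy)phenyl]-1H-inden-3-yl trifluoromethanesulfonate
Conditions: KN(SiMe3)2 (1.05 equiv), THF, −78 °C; PhNTf2 (1.1 equiv), −78 to 0 °C
Reagents that add atoms: N-phenylbis(trifluoromethanesulfonimide), O=S(=O)(N(c1ccccc1)S(=O)(=O)C(F)(F)F)C(F)(F)F
Why: Enol triflate formation: C2–H, flanked by the ketone and an aryl group, is the only position deprotonated by one equivalent of base at −78 °C, and O-triflation of the enolate fixes the C1=C2 double bond while the doubly benzylic C3–H is not touched.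

Step 7
Reactants: 10 (1R)-5,7-bis(benzyloxy)-2-[4-(benzyloxy)phenyl]-1-[3,5-bis(benzyloxy)phenyl]-1H-inden-3-yl trifluoromethanesulfonate, 11 4-(benzyloxy)benzaldehyde
Product: 12 [(1S)-5,7-bis(benzyloxy)-2-[4-(benzyloxy)phenyl]-1-[3,5-bis(benzyloxy)phenyl]-1H-inden-3-yl][4-(benzyloxy)phenyl]methanol (both carbinol epimers)
Conditions: CrCl2 (6 equiv), NiCl2 (5 mol%), 11 (2 equiv), DMF, rt
Reagents that add atoms: none
Why: Nozaki–Hiyama–Kishi reaction: nickel-catalysed insertion into the alkenyl triflate, transmetalation to chromium and addition of the weakly basic alkenylchromium species to the aldehyde attach the future aroyl carbon to C1 under neutral conditions that cannot epimerise C3; the new carbinol centre forms without control and is removed in step 8.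

Step 8
Reactants: 12 [(1S)-5,7-bis(benzyloxy)-2-[4-(benzyloxy)phenyl]-1-[3,5-bis(benzyloxy)phenyl]-1H-inden-3-yl][4-(benzyloxy)phenyl]methanol
Product: 13 [(1S)-5,7-bis(benzyloxy)-2-[4-(benzyloxy)phenyl]-1-[3,5-bis(benzyloxy)phenyl]-1H-inden-3-yl][4-(benzyloxy)phenyl]methanone
Conditions: activated MnO2 (excess), CH2Cl2, rt
Reagents that add atoms: none
Why: Oxidation of the doubly activated (allylic and benzylic) secondary alcohol by activated MnO2 proceeds under neutral heterogeneous conditions, which protects the now acidic C3–H of the cross-conjugated indenyl ketone from base- or acid-induced racemisation.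

Step 9
Reactants: 13 [(1S)-5,7-bis(benzyloxy)-2-[4-(benzyloxy)phenyl]-1-[3,5-bis(benzyloxy)phenyl]-1H-inden-3-yl][4-(benzyloxy)phenyl]methanone
Product: 14 [(1R,2R,3R)-3-(3,5-dihydroxyphenyl)-4,6-dihydroxy-2-(4-hydroxyphenyl)-2,3-dihydro-1H-inden-1-yl](4-hydroxyphenyl)methanone (all-cis)
Conditions: H2 (1–3 atm), Pd/C (10 wt% palladium on carbon), EtOAc–MeOH, rt, stopped after uptake of 7 equiv H2
Reagents that add atoms: none
Why: Heterogeneous catalytic hydrogenation adds both hydrogens to the tetrasubstituted C1=C2 bond from the face opposite the C3 aryl group (substrate control, syn addition), so that C1 and C2 are set in one event with the aroyl and 4-hydroxyphenyl groups cis to the C3 aryl group, and hydrogenolysis of the six benzyl ethers under the same neutral conditions frees the phenols without an acid or base that could epimerise C1.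

Compound list
1 | 3,5-bis(benzyloxy)benzaldehyde | O=Cc1cc(OCc2ccccc2)cc(OCc2ccccc2)c1 | starting material
2 | 2-bromo-3,5-bis(benzyloxy)benzaldehyde | O=Cc1cc(OCc2ccccc2)cc(OCc2ccccc2)c1Br | intermediate
3 | 1-[3,5-bis(benzyloxy)phenyl]ethan-1-one | CC(=O)c1cc(OCc2ccccc2)cc(OCc2ccccc2)c1 | starting material
4 | 1-[3,5-bis(benzyloxy)phenyl]ethenyl trifluoromethanesulfonate | C=C(OS(=O)(=O)C(F)(F)F)c1cc(OCc2ccccc2)cc(OCc2ccccc2)c1 | intermediate
5 | 2-{1-[3,5-bis(benzyloxy)phenyl]ethenyl}-4,4,5,5-tetramethyl-1,3,2-dioxaborolane | C=C(B1OC(C)(C)C(C)(C)O1)c1cc(OCc2ccccc2)cc(OCc2ccccc2)c1 | intermediate (not isolated)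
6 | 3,5-bis(benzyloxy)-2-{1-[3,5-bis(benzyloxy)phenyl]ethenyl}benzaldehyde | O=Cc1cc(OCc2ccccc2)cc(OCc2ccccc2)c1C(=C)c1cc(OCc2ccccc2)cc(OCc2ccccc2)c1 | intermediate
7 | (3R)-4,6-bis(benzyloxy)-3-[3,5-bis(benzyloxy)phenyl]-2,3-dihydro-1H-inden-1-one | O=C1C[C@H](c2cc(OCc3ccccc3)cc(OCc3ccccc3)c2)c2c(OCc3ccccc3)cc(OCc3ccccc3)cc12 | intermediate
8 | 1-(benzyloxy)-4-bromobenzene | Brc1ccc(OCc2ccccc2)cc1 | starting material
9 | (2R,3R)-4,6-bis(benzyloxy)-2-[4-(benzyloxy)phenyl]-3-[3,5-bis(benzyloxy)phenyl]-2,3-dihydro-1H-inden-1-one (2,3-trans) | O=C1[C@@H](c2ccc(OCc3ccccc3)cc2)[C@H](c2cc(OCc3ccccc3)cc(OCc3ccccc3)c2)c2c(OCc3ccccc3)cc(OCc3ccccc3)cc12 | intermediate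
10 | (1R)-5,7-bis(benzyloxy)-2-[4-(benzyloxy)phenyl]-1-[3,5-bis(benzyloxy)phenyl]-1H-inden-3-yl trifluoromethanesulfonate | O=S(=O)(OC1=C(c2ccc(OCc3ccccc3)cc2)[C@H](c2cc(OCc3ccccc3)cc(OCc3ccccc3)c2)c2c(OCc3ccccc3)cc(OCc3ccccc3)cc12)C(F)(F)F | intermediate
11 | 4-(benzyloxy)benzaldehyde | O=Cc1ccc(OCc2ccccc2)cc1 | starting material
12 | [(1S)-5,7-bis(benzyloxy)-2-[4-(benzyloxy)phenyl]-1-[3,5-bis(benzyloxy)phenyl]-1H-inden-3-yl][4-(benzyloxy)phenyl]methanol (both carbinol epimers) | OC(c1ccc(OCc2ccccc2)cc1)C1=C(c2ccc(OCc3ccccc3)cc2)[C@H](c2cc(OCc3ccccc3)cc(OCc3ccccc3)c2)c2c(OCc3ccccc3)cc(OCc3ccccc3)cc12 | intermediate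
13 | [(1S)-5,7-bis(benzyloxy)-2-[4-(benzyloxy)phenyl]-1-[3,5-bis(benzyloxy)phenyl]-1H-inden-3-yl][4-(benzyloxy)phenyl]methanone | O=C(c1ccc(OCc2ccccc2)cc1)C1=C(c2ccc(OCc3ccccc3)cc2)[C@H](c2cc(OCc3ccccc3)cc(OCc3ccccc3)c2)c2c(OCc3ccccc3)cc(OCc3ccccc3)cc12 | intermediate
14 | [(1R,2R,3R)-3-(3,5-dihydroxyphenyl)-4,6-dihydroxy-2-(4-hydroxyphenyl)-2,3-dihydro-1H-inden-1-yl](4-hydroxyphenyl)methanone | O=C(c1ccc(O)cc1)[C@H]1c2cc(O)cc(O)c2[C@@H](c2cc(O)cc(O)c2)[C@H]1c1ccc(O)cc1 | target

Total step count: 9.
Longest linear sequence: 8 steps (3 → 4 → 6 → 7 → 9 → 10 → 12 → 13 → 14).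

Steps most likely to fail

Step 4. The cationic rhodium catalyst may be sequestered by the many electron-rich arenes, decarbonylation of the acyl rhodium hydride may compete, or the extra ortho benzyloxy group may erode face discrimination in the hydride insertion. Fallback: setting out from 6, the ring would be closed by a Lewis acid-promoted Prins-type cyclisation (BF3·OEt2, CH2Cl2, −78 °C). The terminal alkene carbon attacks the activated aldehyde (the same C1–C2 bond), and the diaryl-stabilised C3 cation loses a proton from C2 to give racemic 4,6-bis(benzyloxy)-3-[3,5-bis(benzyloxy)phenyl]-1H-inden-1-ol F1. Oxidation with MnO2 (CH2Cl2, rt) would give 4,6-bis(benzyloxy)-3-[3,5-bis(benzyloxy)phenyl]-1H-inden-1-one F2. A copper hydride-catalysed asymmetric conjugate reduction (Cu(OAc)2, (R)-DTBM-SEGPHOS, (EtO)2MeSiH, t-BuOH, toluene, 0 °C; ligand enantiomer chosen to give the 3R product) would then return to the route at 7, with the enantio-induction moved from the ring closure to a hydride conjugate addition.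

Step 9. Palladium may migrate the alkene into the C2=C3 position with loss of the C3 configuration, facial selectivity on the tetrasubstituted alkene may be incomplete, the aryl ketone may be over-reduced, or C1 may epimerise on the catalyst. Fallback: setting out from 13, the alkene would be reduced by electron transfer instead of on a metal surface. SmI2 (2.5 equiv, THF–MeOH, −78 °C) should effect conjugate reduction with kinetic protonation of C2 and then of the samarium enolate at C1 from the face opposite the aryl groups, giving the all-cis hexabenzyl ether [(1R,2R,3R)-4,6-bis(benzyloxy)-2-[4-(benzyloxy)phenyl]-3-[3,5-bis(benzyloxy)phenyl]-2,3-dihydro-1H-inden-1-yl][4-(benzyloxy)phenyl]methanone F3. Hydrogenolysis of the benzyl ethers alone (H2, Pd(OH)2/C, EtOAc, rt) would then return to the route at 14.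

Step 7. Nickel insertion into the hindered alkenyl triflate may be slow, the alkenylchromium species may be protonated to the triflate-free indene, or the doubly benzylic allylic alcohol may ionise during isolation. Fallback: setting out from 10, the aroyl group would be installed in one palladium-catalysed step by carbonylative Stille coupling (Pd(PPh3)4, LiCl, CO 1 atm, THF, 60 °C, base-free) with tributyl[4-(benzyloxy)phenyl]stannane F4, itself made from 8 (n-BuLi, THF, −78 °C; then Bu3SnCl). This returns to the route at 13 and bypasses 12.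

Further compounds
F1 | step 4 | 4,6-bis(benzyloxy)-3-[3,5-bis(benzyloxy)phenyl]-1H-inden-1-ol (racemic) | OC1C=C(c2cc(OCc3ccccc3)cc(OCc3ccccc3)c2)c2c(OCc3ccccc3)cc(OCc3ccccc3)cc12
F2 | step 4 | 4,6-bis(benzyloxy)-3-[3,5-bis(benzyloxy)phenyl]-1H-inden-1-one | O=C1C=C(c2cc(OCc3ccccc3)cc(OCc3ccccc3)c2)c2c(OCc3ccccc3)cc(OCc3ccccc3)cc12
F3 | step 9 | [(1R,2R,3R)-4,6-bis(benzyloxy)-2-[4-(benzyloxy)phenyl]-3-[3,5-bis(benzyloxy)phenyl]-2,3-dihydro-1H-inden-1-yl][4-(benzyloxy)phenyl]methanone | O=C(c1ccc(OCc2ccccc2)cc1)[C@H]1c2cc(OCc3ccccc3)cc(OCc3ccccc3)c2[C@@H](c2cc(OCc3ccccc3)cc(OCc3ccccc3)c2)[C@H]1c1ccc(OCc2ccccc2)cc1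
F4 | step 7 | tributyl[4-(benzyloxy)phenyl]stannane | CCCC[Sn](CCCC)(CCCC)c1ccc(OCc2ccccc2)cc1
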